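## Analysis of the target

The target (compound 23) is a (3S)-3-hydroxyisoflavanone. Ring A is the benzo ring of a chroman-4-one and carries the 7-hydroxyl; ring C holds O1, the C2 methylene, C3 and the C4 ketone; ring B is a pentasubstituted benzene bound to C3 through C1', with 2'-OH, 3'-OH, 4'-OMe and a 5'-prenyl group. C3 is the only stereocentre, a fully substituted carbinol flanked by the ketone, the oxymethylene and the electron-rich ring B. It has no hydrogen and cannot epimerise by enolisation, but it can be lost by acid ionisation (assisted by the 2'-hydroxyl and 4'-methoxyl) or by retro-aldol and acyloin-type shifts once its alkoxide is free next to the ketone. The catechol-type 2',3'-diol is oxidisable, and the prenyl olefin rules out hydrogenolysis, strong protic acid and electrophilic oxidants late in the route. The difficulty lies in building the tetrasubstituted C3 as one enantiomer and in placing five different substituents on ring B in the right order. The route rests on one structural feature: O2' stands 1,4 to C4 (O2'–C2'–C1'–C3–C4), so C4 can be kept at the acid oxidation level as a five-membered aryl lactone on ring B. C4a of ring A reaches that carbonyl through C8a–O1–C2–C3, so an anion at C4a can take over the acyl carbon, close ring C and set O2' free.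

## Retrosynthetic reasoning

**23 from 22.** No skeletal bond is cut; three Si–O bonds are. This choice fixes the protecting groups for the whole route. The last step should use neither protic acid (ionisation at C3, prenyl group), nor hydrogen (prenyl group), nor unbuffered base (ketol, catechol). Silyl ethers on O7, O3' and O3 fall together to buffered fluoride, so 22 is the 3-O-triethylsilyl-7,3'-bis-O-triisopropylsilyl ether of 23. O2' is already free in 22 because it is the leaving group of the key step.

**22 from 19.** The C4–C4a bond is cut. Cutting here separates an intact ring A, as a carbanion at C4a marked by a bromine, from a ring-B fragment that holds C4 as an acyl group. The 2'-oxygen holds that acyl carbon as a lactone, so 19 is a benzofuran-2-one with a 2-bromoaryloxymethyl group, a silyloxy group and the lactone carbonyl on its C3. The gains are that the stereocentre is complete and inert before the step, ring C closes in the same event, O2' needs no protecting group, and the acyl donor is an activated aryl ester. The forward reaction has to generate the aryllithium without touching the lactone and then transfer the acyl group from O2' to C4a.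

**19 from 17 and 18.** The side chain is cut at its double bond. 17 carries an allyl group, which cross-metathesis with 18 turns into prenyl. The allyl group survives the two acid-promoted steps earlier in the route (ketal hydrolysis and lactonisation); a prenyl group would be at risk there. Placed here, the trisubstituted olefin meets only the organolithium and fluoride.

**17 from 15.** Two O–Si bonds are cut. 15 has a hindered phenol at C7 and a tertiary hydroxyl at C3, which are silylated in order of accessibility in one flask.

**15 from 13 and 6.** The C3–C3a bond (C3–C1' of the target) and the lactone C–O bond are cut. The aryl–carbinol bond is the one bond to the stereocentre that can be made by attack of a nucleophilic arene on a prochiral ketone. The ketone is the 2-oxo ester 6, which already holds ring A, O1, C2, C3 and C4. The arene is catechol 13. Its C1 hydroxyl directs attack to the adjacent carbon (the only free position ortho to a hydroxyl, and para to the methoxy group) and then closes the lactone. The forward reaction has to select one face of the ketone.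

**6 from 4, 4 from 2 and 3, 2 from 1.** The ketone of 6 comes from the methylene of 4 by oxidative cleavage. The O1–C2 bond comes from alkylation of phenol 2 with the allylic bromide 3. 2 comes from 1 by silylation of the hydroxyl remote from bromine. The bromine in 1 is already ortho to the future O1 and para to the future O7, so no regioselective halogenation is needed.

**13 from 12, 11, 9, and from 7 and 8.** The C-allyl bond ortho to the methoxy group cannot be made by direct alkylation of a methoxycatechol, where two resorcinol-type positions compete. The allyl group is therefore delivered from oxygen by a Claisen rearrangement before that oxygen is methylated. In 7 the two neighbouring oxygens are tied as an acetonide and the single free phenol has one free ortho carbon, the one required. O-Allylation (9), rearrangement (11), methylation (12) and ketal hydrolysis give 13.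

## Alternatives that were turned down

**Alternative 1: Diels–Alder construction of ring A.**
- Disconnection: C4a–C8a and C5–C6. Ring A is built from an oxygenated four-carbon diene (a bis-silyl ketene acetal from an acetoacetate on the C2 oxygen) and an alkynyl ketone at C4.
- Forward key step: an intramolecular cycloaddition closes rings C and A together. Elimination of the silyloxy group at C8a aromatises and gives A1, the 3,2',3'-tris-O-methoxymethyl ether of the target with free 7-hydroxyl.
- For: two rings and two C–C bonds in one step, no organometallic reagent, and a free 7-hydroxyl.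
- Against:
  - The substrate is an acyclic chain whose tetrasubstituted C3 carries an ynone, an acyloxymethyl group, an acetal and ring B. It is harder to make as one enantiomer than a benzofuranone, and no ring locks the carbinol.
  - A silyl ketene acetal beside a terminal ynone invites intermolecular Mukaiyama–Michael addition.
  - At C8a either the silyloxy group or ring oxygen O1 can leave, and loss of O1 would reopen ring C.
  - Ring A is assembled from small pieces although a suitable resorcinol is for sale.
  - A1 needs acid to lose its acetals.
- Comparison: Alternative 1 is stronger on bond formation in the key step. The chosen route offers a short path from aromatic building blocks, a key step with one nucleophile and one electrophile, and a fluoride endgame.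

**Alternative 2: aryne annulation.**
- Disconnection: O1–C8a and C4–C4a. Ring A arrives as an aryne.
- Forward key step: the primary alkoxide of a β-hydroxy ester carrying the C3 carbinol adds at the future C8a, and the aryl anion formed at C4a closes on the ester to give A2.
- For: highly convergent. One step makes the two bonds that the chosen route makes in steps 2 and 11, and the carbanion is again born next to its electrophile.
- Against:
  - An unsymmetrical aryne needs a regiocontrol element. A2 carries a chlorine at C5 that must be removed reductively beside an aryl ketone.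
  - A2 lacks the prenyl group, so a C–C bond must still be made on the crowded ring B after the key step.
  - Protonation of the aryl anion by the hydroxy ester competes with acylation.
  - The aryne can be trapped by the electron-rich ring B.
- Comparison: Alternative 2 is stronger on convergence. The chosen route fixes the carbanion site by a bromine that is consumed in the step, carries the complete ring B through, and needs no corrective steps afterwards.

**Alternative 3: carbene-catalysed crossed benzoin.**
- Disconnection: C3–C4. A ring-A aldehyde (the future C4) is tethered through O1–C2 to a ring-B aryl ketone (the future C3).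
- Forward key step: the carbene turns the aldehyde into an acyl anion equivalent that adds to the ketone. This closes ring C, sets C3 and gives A3.
- For: the stereocentre and the ring are made in one catalytic step. Enantioselective intramolecular crossed benzoin closure to 3-hydroxychroman-4-ones is an established reaction type. A3 is three acetals away from the target. On stereochemical economy and probably on step count this alternative is stronger.
- Against:
  - The acceptor is an aryl ketone whose aryl group is ring B, with an ortho alkoxy group and three donors. It is twisted and electron-rich, a poor electrophile, and far from the simple ketones on which high selectivity rests.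
  - Benzoin addition is reversible, so the enantiomeric purity is exposed to retro-benzoin.
  - Making the α-aryloxy ketone requires acylation or α-halogenation on a ring that bears the prenyl group.
  - The final acetal removal needs acid on the sensitive carbinol.
- Comparison: the chosen route offers an irreversible ring closure and an acyl acceptor whose reactivity does not depend on ring B. The stereocentre sits in a rigid lactone that can be checked and enriched before the key step.

Key step: step 11

Assumption: the sense of induction in step 8 cannot be derived with confidence for this oxo ester. The quinine-derived catalyst is written; the quinidine-derived pseudoenantiomer serves if the opposite face is favoured. The configuration of 15 would be secured by anomalous X-ray dispersion from its bromine atom before the route continues.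

Assumption: 2,2-dimethyl-1,3-benzodioxol-4-ol (7) and methyl 2-(bromomethyl)acrylate (3) are taken as commercial.

## Route

Step 1
Reactants: 1 4-bromoresorcinol
Product: 2 2-bromo-5-(triisopropylsilyloxy)phenol
Conditions: TIPSCl (1.0 equiv), imidazole, CH2Cl2, 0 °C
Reagents that add atoms: chlorotriisopropylsilane, CC(C)[Si](Cl)(C(C)C)C(C)C
Why: Silylation of the less hindered hydroxyl; the hydroxyl ortho to bromine is shielded, so the bulky silyl chloride should go to the oxygen para to bromine and leave free the phenol that becomes O1.

Step 2
Reactants: 2 2-bromo-5-(triisopropylsilyloxy)phenol; 3 methyl 2-(bromomethyl)acrylate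
Product: 4 methyl 2-{[2-bromo-5-(triisopropylsilyloxy)phenoxy]methyl}acrylate
Conditions: K2CO3, acetone, rt
Reagents that add atoms: none
Why: Williamson ether synthesis with an ester-activated allylic bromide (direct and allylic displacement give the same ether); it forms the O1–C2 bond under conditions that an aryl silyl ether tolerates.

Step 3
Reactants: 4 methyl 2-{[2-bromo-5-(triisopropylsilyloxy)phenoxy]methyl}acrylate
Product: 6 methyl 3-[2-bromo-5-(triisopropylsilyloxy)phenoxy]-2-oxopropanoate, via racemic diol 5 (not isolated)
Conditions: K2OsO4·2H2O (2 mol %), NaIO4, 2,6-lutidine, dioxane–H2O, rt; then azeotropic drying (toluene)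
Reagents that add atoms: sodium periodate, [Na+].[O-]I(=O)(=O)=O (its oxygen reaches the new ketone through the osmium catalyst)
Why: Lemieux–Johnson oxidation; dihydroxylation of the 1,1-disubstituted alkene and periodate cleavage of diol 5 in the same flask give the 2-oxo ester and formaldehyde. The reagent pair leaves the electron-rich bromoarene alone, and the hydrate formed in water is returned to the ketone on drying.

Step 4
Reactants: 7 2,2-dimethyl-1,3-benzodioxol-4-ol; 8 allyl bromide
Product: 9 4-(allyloxy)-2,2-dimethyl-1,3-benzodioxole
Conditions: K2CO3, acetone, reflux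
Reagents that add atoms: none
Why: Williamson O-allylation of the only free phenol; the acetonide keeps the other two oxygens out of play.

Step 5
Reactants: 9 4-(allyloxy)-2,2-dimethyl-1,3-benzodioxole
Product: 11 5-allyl-2,2-dimethyl-1,3-benzodioxol-4-ol, via ortho-dienone 10 (not isolated)
Conditions: N,N-diethylaniline, 190 °C
Reagents that add atoms: none
Why: Aromatic Claisen rearrangement; the [3,3] shift can end productively only at C5, the one free ortho carbon, and tautomerisation of dienone 10 restores the phenol. This puts the side chain next to the oxygen that becomes the methoxy group.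

Step 6
Reactants: 11 5-allyl-2,2-dimethyl-1,3-benzodioxol-4-ol
Product: 12 5-allyl-4-methoxy-2,2-dimethyl-1,3-benzodioxole
Conditions: MeI, K2CO3, DMF, rt
Reagents that add atoms: iodomethane, CI
Why: O-Methylation of the phenoxide; the phenol that directed the rearrangement becomes the 4'-methoxy group.

Step 7
Reactants: 12 5-allyl-4-methoxy-2,2-dimethyl-1,3-benzodioxole
Product: 13 4-allyl-3-methoxybenzene-1,2-diol
Conditions: TFA–H2O (9:1), 0 °C to rt, argon
Reagents that add atoms: none
Why: Acid hydrolysis of the aryl ketal releases the catechol and acetone. The terminal allyl olefin and the aryl methyl ether are inert to aqueous acid, which is why the side chain is still allyl at this point.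

Step 8
Reactants: 13 4-allyl-3-methoxybenzene-1,2-diol; 6 methyl 3-[2-bromo-5-(triisopropylsilyloxy)phenoxy]-2-oxopropanoate
Product: 15 (S)-5-allyl-3-{[2-bromo-5-(triisopropylsilyloxy)phenoxy]methyl}-3,7-dihydroxy-6-methoxybenzofuran-2(3H)-one, via open hydroxy ester 14 (not isolated)
Conditions: quinine-derived 3,5-bis(trifluoromethyl)phenyl squaramide (10 mol %), CH2Cl2, 4 Å MS, −20 °C; then PPTS (10 mol %), toluene, 60 °C
Reagents that add atoms: none
Why: Enantioselective ortho Friedel–Crafts hydroxyalkylation of an electron-rich phenol with a 2-oxo ester under bifunctional hydrogen-bond catalysis, then lactonisation. The squaramide NH groups bind the 1,2-dicarbonyl unit and the quinuclidine nitrogen holds the C1 hydroxyl, so the carbon ortho to that hydroxyl and para to the methoxy group attacks one face of the ketone and sets C3 as (S). Mild acid then closes the five-membered lactone with loss of methanol, which ties the carbinol into a ring that resists ionisation.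

Step 9
Reactants: 15 (S)-5-allyl-3-{[2-bromo-5-(triisopropylsilyloxy)phenoxy]methyl}-3,7-dihydroxy-6-methoxybenzofuran-2(3H)-one
Product: 17 (S)-5-allyl-3-{[2-bromo-5-(triisopropylsilyloxy)phenoxy]methyl}-6-methoxy-3-(triethylsilyloxy)-7-(triisopropylsilyloxy)benzofuran-2(3H)-one, via 7-O-triisopropylsilyl ether 16 (not isolated)
Conditions: TIPSOTf (1.1 equiv), 2,6-lutidine, CH2Cl2, −78 to −20 °C; then TESOTf (1.5 equiv), −78 to 0 °C
Reagents that add atoms: triisopropylsilyl triflate, CC(C)[Si](OS(=O)(=O)C(F)(F)F)(C(C)C)C(C)C; triethylsilyl triflate, CC[Si](CC)(CC)OS(=O)(=O)C(F)(F)F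
Why: Sequential silylation with silyl triflates and a non-nucleophilic base, which leaves the aryl lactone untouched. The bulky reagent takes the phenol and is too hindered for the neopentyl-like tertiary hydroxyl, which the smaller triethylsilyl triflate then covers.

Step 10
Reactants: 17 (S)-5-allyl-3-{[2-bromo-5-(triisopropylsilyloxy)phenoxy]methyl}-6-methoxy-3-(triethylsilyloxy)-7-(triisopropylsilyloxy)benzofuran-2(3H)-one; 18 2-methyl-2-butene
Product: 19 (S)-3-{[2-bromo-5-(triisopropylsilyloxy)phenoxy]methyl}-6-methoxy-5-(3-methylbut-2-enyl)-3-(triethylsilyloxy)-7-(triisopropylsilyloxy)benzofuran-2(3H)-one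
Conditions: second-generation Grubbs catalyst (H2IMes)(PCy3)Cl2Ru=CHPh (5 mol %), 2-methyl-2-butene–CH2Cl2, 40 °C, sealed tube
Reagents that add atoms: none
Why: Olefin cross-metathesis of an allylarene with excess 2-methyl-2-butene exchanges the terminal methylene for an isopropylidene group and releases propene. The aryl bromide, lactone and silyl ethers are inert to the ruthenium carbene.

Step 11
Reactants: 19 (S)-3-{[2-bromo-5-(triisopropylsilyloxy)phenoxy]methyl}-6-methoxy-5-(3-methylbut-2-enyl)-3-(triethylsilyloxy)-7-(triisopropylsilyloxy)benzofuran-2(3H)-one
Product: 22 (S)-3-[2-hydroxy-4-methoxy-5-(3-methylbut-2-enyl)-3-(triisopropylsilyloxy)phenyl]-3-(triethylsilyloxy)-7-(triisopropylsilyloxy)chroman-4-one, via aryllithium 20 (not isolated), via cis-fused lithium hemiketal alkoxide 21 (not isolated)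
Conditions: t-BuLi (2.1 equiv, slow addition), THF, −95 to −78 °C; AcOH, −78 °C
Reagents that add atoms: none
Why: Parham cyclisation with acyl transfer: tert-butyllithium exchanges the ring-A bromine faster than it can add to the hindered lactone carbonyl, and the second equivalent destroys the tert-butyl bromide formed, so aryllithium 20 arises cleanly at C4a. The carbanion reaches the lactone carbonyl through C8a–O1–C2–C3 and adds in a 6-exo-trig closure that forms the C4–C4a bond and ring C. The adduct 21 is a cis-fused hemiketal alkoxide, the only fusion the five- and six-membered rings allow, and it collapses by expelling the ring-B phenoxide, so the lactone is exchanged for the aryl ketone and O2' is set free. The closest known reaction type is the Parham cyclisation of an ortho-lithiated aryl ether onto a tethered ester or lactone, here with an aryl ester as acyl donor. No stereocentre is created in the product; C3 has no hydrogen and its oxygen is silylated, so neither enolisation nor a retro-aldol or acyloin shift can touch it, and the transient hemiketal centre vanishes on collapse. The step needs exchange before carbonyl addition and no second addition to the new ketone. The first is secured by the rate of aryl bromide–lithium exchange at low temperature and the neopentyl-like shielding of the carbonyl; the second by slow addition of two equivalents and by the neighbouring lithium phenoxide, which deactivates the ketone it has just released. Silyl ethers are used on the three remaining oxygens because they neither direct lithiation nor carry acidic hydrogens.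

Step 12
Reactants: 22 (S)-3-[2-hydroxy-4-methoxy-5-(3-methylbut-2-enyl)-3-(triisopropylsilyloxy)phenyl]-3-(triethylsilyloxy)-7-(triisopropylsilyloxy)chroman-4-one
Product: 23 (S)-3-[2,3-dihydroxy-4-methoxy-5-(3-methylbut-2-enyl)phenyl]-3,7-dihydroxychroman-4-one
Conditions: TBAF (5 equiv), AcOH (5 equiv), THF, 0 °C to rt, argon
Reagents that add atoms: none
Why: Fluoride cleaves the two aryl silyl ethers and the tertiary triethylsilyl ether in one operation. The acetic acid buffer keeps the freed ketol and catechol from meeting basic fluoride, and no protic acid strong enough to ionise C3 or add to the prenyl olefin is used.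

## Compound list

1 | 4-bromoresorcinol | Oc1ccc(Br)c(O)c1 | starting material
2 | 2-bromo-5-(triisopropylsilyloxy)phenol | Oc1cc(O[Si](C(C)C)(C(C)C)C(C)C)ccc1Br | intermediate
3 | methyl 2-(bromomethyl)acrylate | COC(=O)C(=C)CBr | starting material
4 | methyl 2-{[2-bromo-5-(triisopropylsilyloxy)phenoxy]methyl}acrylate | COC(=O)C(=C)COc1cc(O[Si](C(C)C)(C(C)C)C(C)C)ccc1Br | intermediate
5 | methyl 3-[2-bromo-5-(triisopropylsilyloxy)phenoxy]-2-hydroxy-2-(hydroxymethyl)propanoate, racemic | COC(=O)C(O)(CO)COc1cc(O[Si](C(C)C)(C(C)C)C(C)C)ccc1Br | intermediate
6 | methyl 3-[2-bromo-5-(triisopropylsilyloxy)phenoxy]-2-oxopropanoate | COC(=O)C(=O)COc1cc(O[Si](C(C)C)(C(C)C)C(C)C)ccc1Br | intermediate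
7 | 2,2-dimethyl-1,3-benzodioxol-4-ol | CC1(C)Oc2cccc(O)c2O1 | starting material
8 | allyl bromide | C=CCBr | starting material
9 | 4-(allyloxy)-2,2-dimethyl-1,3-benzodioxole | CC1(C)Oc2cccc(OCC=C)c2O1 | intermediate
10 | 5-allyl-2,2-dimethyl-1,3-benzodioxol-4(5H)-one, racemic | CC1(C)OC2=C(O1)C(=O)C(CC=C)C=C2 | intermediate
11 | 5-allyl-2,2-dimethyl-1,3-benzodioxol-4-ol | CC1(C)Oc2ccc(CC=C)c(O)c2O1 | intermediate
12 | 5-allyl-4-methoxy-2,2-dimethyl-1,3-benzodioxole | CC1(C)Oc2ccc(CC=C)c(OC)c2O1 | intermediate
13 | 4-allyl-3-methoxybenzene-1,2-diol | COc1c(CC=C)ccc(O)c1O | intermediate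
14 | methyl (S)-2-(5-allyl-2,3-dihydroxy-4-methoxyphenyl)-3-[2-bromo-5-(triisopropylsilyloxy)phenoxy]-2-hydroxypropanoate | COC(=O)[C@@](O)(COc1cc(O[Si](C(C)C)(C(C)C)C(C)C)ccc1Br)c1cc(CC=C)c(OC)c(O)c1O | intermediate
15 | (S)-5-allyl-3-{[2-bromo-5-(triisopropylsilyloxy)phenoxy]methyl}-3,7-dihydroxy-6-methoxybenzofuran-2(3H)-one | COc1c(CC=C)cc2c(c1O)OC(=O)[C@@]2(O)COc1cc(O[Si](C(C)C)(C(C)C)C(C)C)ccc1Br | intermediate
16 | (S)-5-allyl-3-{[2-bromo-5-(triisopropylsilyloxy)phenoxy]methyl}-3-hydroxy-6-methoxy-7-(triisopropylsilyloxy)benzofuran-2(3H)-one | COc1c(CC=C)cc2c(c1O[Si](C(C)C)(C(C)C)C(C)C)OC(=O)[C@@]2(O)COc1cc(O[Si](C(C)C)(C(C)C)C(C)C)ccc1Br | intermediate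
17 | (S)-5-allyl-3-{[2-bromo-5-(triisopropylsilyloxy)phenoxy]methyl}-6-methoxy-3-(triethylsilyloxy)-7-(triisopropylsilyloxy)benzofuran-2(3H)-one | COc1c(CC=C)cc2c(c1O[Si](C(C)C)(C(C)C)C(C)C)OC(=O)[C@@]2(O[Si](CC)(CC)CC)COc1cc(O[Si](C(C)C)(C(C)C)C(C)C)ccc1Br | intermediate
18 | 2-methyl-2-butene | CC=C(C)C | starting material
19 | (S)-3-{[2-bromo-5-(triisopropylsilyloxy)phenoxy]methyl}-6-methoxy-5-(3-methylbut-2-enyl)-3-(triethylsilyloxy)-7-(triisopropylsilyloxy)benzofuran-2(3H)-one | COc1c(CC=C(C)C)cc2c(c1O[Si](C(C)C)(C(C)C)C(C)C)OC(=O)[C@@]2(O[Si](CC)(CC)CC)COc1cc(O[Si](C(C)C)(C(C)C)C(C)C)ccc1Br | intermediate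
20 | ring-A aryllithium from 19 (lithium in place of bromine) | COc1c(CC=C(C)C)cc2c(c1O[Si](C(C)C)(C(C)C)C(C)C)OC(=O)[C@@]2(O[Si](CC)(CC)CC)COc1cc(O[Si](C(C)C)(C(C)C)C(C)C)ccc1[Li] | intermediate
21 | cis-fused lithium hemiketal alkoxide (pterocarpan skeleton, both ring-fusion carbons S) | COc1c(CC=C(C)C)cc2c(c1O[Si](C(C)C)(C(C)C)C(C)C)O[C@]3([O-])[C@@]2(O[Si](CC)(CC)CC)COc1cc(O[Si](C(C)C)(C(C)C)C(C)C)ccc13.[Li+] | intermediate
22 | (S)-3-[2-hydroxy-4-methoxy-5-(3-methylbut-2-enyl)-3-(triisopropylsilyloxy)phenyl]-3-(triethylsilyloxy)-7-(triisopropylsilyloxy)chroman-4-one | COc1c(CC=C(C)C)cc([C@]2(O[Si](CC)(CC)CC)COc3cc(O[Si](C(C)C)(C(C)C)C(C)C)ccc3C2=O)c(O)c1O[Si](C(C)C)(C(C)C)C(C)C | intermediate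
23 | (S)-3-[2,3-dihydroxy-4-methoxy-5-(3-methylbut-2-enyl)phenyl]-3,7-dihydroxychroman-4-one | COc1c(CC=C(C)C)cc([C@]2(O)COc3cc(O)ccc3C2=O)c(O)c1O | target

## Step count and least certain steps

Total step count: 12. Longest linear sequence: 9 steps (7 to 23, steps 4 to 12). The ring-A branch (steps 1 to 3) joins at step 8.

**Step 11 (key step).** The most likely failure is direct addition of the alkyllithium to the strained aryl lactone, or a second addition to the ketone once the phenoxide has left; both would compete if exchange or ring closure is slower than expected next to the crowded C3. The fallback sets out from 19 and comes back at 23. The lactone is opened with the aluminium amide made from AlMe3 and N,O-dimethylhydroxylamine hydrochloride to (S)-3-[2-bromo-5-(triisopropylsilyloxy)phenoxy]-2-[2-hydroxy-4-methoxy-5-(3-methylbut-2-enyl)-3-(triisopropylsilyloxy)phenyl]-N-methoxy-N-methyl-2-(triethylsilyloxy)propanamide F1. The freed phenol is capped with TESCl and imidazole to its triethylsilyl ether F2. Bromine–lithium exchange then closes ring C on the Weinreb amide, whose chelated adduct cannot take a second nucleophile, to give the fully silylated isoflavanone (S)-3-[4-methoxy-5-(3-methylbut-2-enyl)-2-(triethylsilyloxy)-3-(triisopropylsilyloxy)phenyl]-3-(triethylsilyloxy)-7-(triisopropylsilyloxy)chroman-4-one F3. The buffered fluoride treatment of step 12 removes all four silyl groups and gives 23.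

**Step 8.** Three processes can fail: slow addition to a non-fluorinated, hindered 2-oxo ester; amine-catalysed self-aldol condensation of the enolisable oxo ester; and poor facial selectivity, since the catalyst was developed on more activated ketones. The fallback sets out from 13 and 6 and comes back at 15. The bromomagnesium phenoxide of 13 (EtMgBr, toluene–CH2Cl2) is combined with 6 in a chelation-controlled ortho-hydroxyalkylation, and acid lactonisation gives the racemic lactone rac-5-allyl-3-{[2-bromo-5-(triisopropylsilyloxy)phenoxy]methyl}-3,7-dihydroxy-6-methoxybenzofuran-2(3H)-one F4. Preparative chromatography on a chiral stationary phase separates this into 15 and its (R)-enantiomer F5, which is set aside.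

**Step 3.** Dihydroxylation of the electron-poor acrylate may be slow, and the enolisable oxo ester may hydrate and self-condense in the aqueous oxidising medium. The fallback sets out from 2 and comes back at 6. Phenol 2 opens racemic methyl oxirane-2-carboxylate at its methylene carbon (K2CO3 cat., DMF, 60 °C) to give methyl 3-[2-bromo-5-(triisopropylsilyloxy)phenoxy]-2-hydroxypropanoate F6. Dess–Martin periodinane in dry CH2Cl2 oxidises this secondary alcohol to 6 without water.

**Step 1.** Site selection between the two hydroxyls may be incomplete, or double silylation may occur. The fallback sets out from 1 and comes back at 2. Both hydroxyls are silylated (TIPSCl in excess, imidazole, DMF) to 1-bromo-2,4-bis(triisopropylsilyloxy)benzene F7. K2CO3 in methanol is then expected to remove first the silyl group on the oxygen ortho to bromine, whose phenoxide is the better leaving group, which gives 2.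

## Further compounds

F1 | step 11 | (S)-3-[2-bromo-5-(triisopropylsilyloxy)phenoxy]-2-[2-hydroxy-4-methoxy-5-(3-methylbut-2-enyl)-3-(triisopropylsilyloxy)phenyl]-N-methoxy-N-methyl-2-(triethylsilyloxy)propanamide | COc1c(CC=C(C)C)cc([C@](O[Si](CC)(CC)CC)(COc2cc(O[Si](C(C)C)(C(C)C)C(C)C)ccc2Br)C(=O)N(C)OC)c(O)c1O[Si](C(C)C)(C(C)C)C(C)C
F2 | step 11 | (S)-3-[2-bromo-5-(triisopropylsilyloxy)phenoxy]-N-methoxy-2-[4-methoxy-5-(3-methylbut-2-enyl)-2-(triethylsilyloxy)-3-(triisopropylsilyloxy)phenyl]-N-methyl-2-(triethylsilyloxy)propanamide | COc1c(CC=C(C)C)cc([C@](O[Si](CC)(CC)CC)(COc2cc(O[Si](C(C)C)(C(C)C)C(C)C)ccc2Br)C(=O)N(C)OC)c(O[Si](CC)(CC)CC)c1O[Si](C(C)C)(C(C)C)C(C)C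
F3 | step 11 | (S)-3-[4-methoxy-5-(3-methylbut-2-enyl)-2-(triethylsilyloxy)-3-(triisopropylsilyloxy)phenyl]-3-(triethylsilyloxy)-7-(triisopropylsilyloxy)chroman-4-one | COc1c(CC=C(C)C)cc([C@]2(O[Si](CC)(CC)CC)COc3cc(O[Si](C(C)C)(C(C)C)C(C)C)ccc3C2=O)c(O[Si](CC)(CC)CC)c1O[Si](C(C)C)(C(C)C)C(C)C
F4 | step 8 | rac-5-allyl-3-{[2-bromo-5-(triisopropylsilyloxy)phenoxy]methyl}-3,7-dihydroxy-6-methoxybenzofuran-2(3H)-one | COc1c(CC=C)cc2c(c1O)OC(=O)C2(O)COc1cc(O[Si](C(C)C)(C(C)C)C(C)C)ccc1Br
F5 | step 8 | (R)-5-allyl-3-{[2-bromo-5-(triisopropylsilyloxy)phenoxy]methyl}-3,7-dihydroxy-6-methoxybenzofuran-2(3H)-one | COc1c(CC=C)cc2c(c1O)OC(=O)[C@]2(O)COc1cc(O[Si](C(C)C)(C(C)C)C(C)C)ccc1Br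
F6 | step 3 | methyl 3-[2-bromo-5-(triisopropylsilyloxy)phenoxy]-2-hydroxypropanoate, racemic | COC(=O)C(O)COc1cc(O[Si](C(C)C)(C(C)C)C(C)C)ccc1Br
F7 | step 1 | 1-bromo-2,4-bis(triisopropylsilyloxy)benzene | CC(C)[Si](Oc1ccc(Br)c(O[Si](C(C)C)(C(C)C)C(C)C)c1)(C(C)C)C(C)C
A1 | alternative 1 | (S)-7-hydroxy-3-(methoxymethoxy)-3-[4-methoxy-2,3-bis(methoxymethoxy)-5-(3-methylbut-2-enyl)phenyl]chroman-4-one | COc1c(CC=C(C)C)cc([C@]2(OCOC)COc3cc(O)ccc3C2=O)c(OCOC)c1OCOC
A2 | alternative 2 | (S)-5-chloro-3,7-bis(methoxymethoxy)-3-[4-methoxy-2,3-bis(methoxymethoxy)phenyl]chroman-4-one | COc1ccc([C@]2(OCOC)COc3cc(OCOC)cc(Cl)c3C2=O)c(OCOC)c1OCOC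
A3 | alternative 3 | (S)-3-hydroxy-7-(methoxymethoxy)-3-[4-methoxy-2,3-bis(methoxymethoxy)-5-(3-methylbut-2-enyl)phenyl]chroman-4-one | COc1c(CC=C(C)C)cc([C@]2(O)COc3cc(OCOC)ccc3C2=O)c(OCOC)c1OCOC
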